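**Strategy.** Everything rests on cutting the C3=C4 alkene and the C2–O bond of the undecatriene chain (C1–C11). The S carbinol carbon C2, which bears the acetate and the CH2 bound to position 3 of a furan ring, sits directly on the CH end of the E-trisubstituted C3=C4(CH3)–C5H2 alkene. One flask operation on the α-unbranched 3-(furan-3-yl)propanal installs this oxygen enantioselectively under D-proline catalysis and olefinates the labile α-oxy aldehyde with an α-methyl ester ylide; the ester carbon of the resulting γ-oxygenated E-enoate becomes C5. The same aldehyde also supplies the dienyl half, joined at C5–C6 by a Pd(PPh3)4-catalysed allyl–alkenyl coupling.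

Key step: step 4

Assumption: the sense of induction follows the established behaviour of proline in α-aminoxylation (L-proline gives R α-aminoxy aldehydes), so D-proline is used for the S centre; the anilino fragment lost in step 5 is written as azobenzene, the redox-neutral outcome.

Step 1
Reactants: 1 furan-3-carbaldehyde; 2 trimethyl phosphonoacetate
Product: 3 methyl (2E)-3-(furan-3-yl)prop-2-enoate
Conditions: NaH, THF, 0 °C to rt
Reagents that add atoms: trimethyl phosphonoacetate 2, COC(=O)CP(=O)(OC)OC
Why: Horner–Wadsworth–Emmons olefination of an aromatic aldehyde with a stabilised phosphonate anion should give the E-enoate, because the reversible addition funnels through the anti oxaphosphetane.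

Step 2
Reactants: 3 methyl (2E)-3-(furan-3-yl)prop-2-enoate
Product: 4 methyl 3-(furan-3-yl)propanoate
Conditions: NaBH4, NiCl2·6H2O (10 mol%), MeOH, 0 °C
Reagents that add atoms: none
Why: Conjugate reduction by Ni2B (nickel boride) formed in the flask should saturate only the electron-poor alkene, leaving the aromatic furan and the methyl ester (matched to the solvent) unchanged.

Step 3
Reactants: 4 methyl 3-(furan-3-yl)propanoate
Product: 5 3-(furan-3-yl)propanal
Conditions: i-Bu2AlH (1.05 equiv), CH2Cl2, −78 °C; MeOH, then aq. potassium sodium tartrate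
Reagents that add atoms: none
Why: Partial ester reduction with one equivalent of i-Bu2AlH at −78 °C should stop at the aluminium hemiacetal, which releases the aldehyde only on work-up.

Step 4
Reactants: 5 3-(furan-3-yl)propanal (1.2 equiv); 6 nitrosobenzene (1.0 equiv, limiting); 7 D-proline (catalyst); 8 ethyl 2-(triphenylphosphoranylidene)propanoate
Product: 10 ethyl (2E,4S)-5-(furan-3-yl)-2-methyl-4-[(phenylamino)oxy]pent-2-enoate, via α-anilinooxy aldehyde 9 (not isolated)
Conditions: 7 (20 mol%), DMSO, rt, until the green colour of 6 has gone; then 8 (1.5 equiv), CH2Cl2, 0 °C to rt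
Reagents that add atoms: nitrosobenzene 6, O=Nc1ccccc1; ethyl 2-(triphenylphosphoranylidene)propanoate 8, CCOC(=O)C(C)=P(c1ccccc1)(c1ccccc1)c1ccccc1
Why: Condensation of 5 with D-proline gives the E-enamine, whose carboxylic acid hydrogen-bonds to the nitroso nitrogen so that the oxygen end of 6 is delivered to one face of the enamine carbon through an ordered chair-like transition state; hydrolysis frees aldehyde 9 and the catalyst, and the ester-stabilised ylide 8 then adds to 9 and collapses through the oxaphosphetane to the E-enoate. The closest known reaction type is the proline-catalysed α-aminoxylation of unbranched aldehydes with nitrosobenzene followed in the same flask by Wittig or Horner–Wadsworth–Emmons olefination. No ring is closed. The single new stereocentre (C4 of 10) is set by the catalyst: L-proline gives R α-aminoxy aldehydes, so D-proline should give S, and replacing CHO by CH=C leaves the priority order unchanged. The step needs O- over N-attack, a single oxygenation, no racemisation of 9 and E geometry; these are secured by the acid-activated nitroso group, the limiting amount of 6 on the unbranched α-CH2 of 5, immediate trapping at 0 °C and the reversibly adding stabilised ylide, while the 3-alkylfuran is inert to both reagents.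

Step 5
Reactants: 10 ethyl (2E,4S)-5-(furan-3-yl)-2-methyl-4-[(phenylamino)oxy]pent-2-enoate
Product: 11 ethyl (2E,4S)-5-(furan-3-yl)-4-hydroxy-2-methylpent-2-enoate
Conditions: Cu(OAc)2·H2O (30 mol%), EtOH, rt
Reagents that add atoms: none
Why: N–O bond cleavage of an O-alkyl-N-arylhydroxylamine promoted by divalent copper should free the alcohol under neutral conditions without touching the C–O bond of the stereocentre, the enoate or the furan; the E-enoate cannot lactonise.

Step 6
Reactants: 11 ethyl (2E,4S)-5-(furan-3-yl)-4-hydroxy-2-methylpent-2-enoate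
Product: 12 ethyl (2E,4S)-4-[(tert-butyldimethylsilyl)oxy]-5-(furan-3-yl)-2-methylpent-2-enoate
Conditions: TBSCl, imidazole, DMF, rt
Reagents that add atoms: tert-butyldimethylsilyl chloride, CC(C)(C)[Si](C)(C)Cl
Why: Imidazole-promoted silylation of the secondary alcohol gives an ether that survives hydride reduction, bromination and zerovalent palladium, where an allylic ester at this carbon would be cleaved or ionised.

Step 7
Reactants: 12 ethyl (2E,4S)-4-[(tert-butyldimethylsilyl)oxy]-5-(furan-3-yl)-2-methylpent-2-enoate
Product: 13 (2E,4S)-4-[(tert-butyldimethylsilyl)oxy]-5-(furan-3-yl)-2-methylpent-2-en-1-ol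
Conditions: i-Bu2AlH (2.3 equiv), CH2Cl2, −78 °C; aq. potassium sodium tartrate
Reagents that add atoms: none
Why: 1,2-Reduction of the enoate with excess i-Bu2AlH should give the E allylic alcohol without conjugate reduction and without touching the silyl ether or the stereocentre.

Step 8
Reactants: 13 (2E,4S)-4-[(tert-butyldimethylsilyl)oxy]-5-(furan-3-yl)-2-methylpent-2-en-1-ol
Product: 14 tert-butyl{[(2S,3E)-5-bromo-1-(furan-3-yl)-4-methylpent-3-en-2-yl]oxy}dimethylsilane
Conditions: CBr4, PPh3, CH2Cl2, 0 °C; used directly
Reagents that add atoms: carbon tetrabromide, BrC(Br)(Br)Br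
Why: Appel bromination displaces the oxyphosphonium group of the primary allylic alcohol by bromide in an SN2 step, under neutral conditions that should avoid allylic transposition and spare furan and silyl ether.

Step 9
Reactants: 5 3-(furan-3-yl)propanal; 15 2-(triphenylphosphoranylidene)propanal
Product: 16 (2E)-5-(furan-3-yl)-2-methylpent-2-enal
Conditions: toluene, 90 °C
Reagents that add atoms: 2-(triphenylphosphoranylidene)propanal 15, CC(C=O)=P(c1ccccc1)(c1ccccc1)c1ccccc1
Why: Wittig olefination with the formyl-stabilised α-methyl ylide should give the E enal, and the conjugated product aldehyde is too unreactive towards this ylide to be olefinated again.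

Step 10
Reactants: 16 (2E)-5-(furan-3-yl)-2-methylpent-2-enal; 17 dimethyl (1-diazo-2-oxopropyl)phosphonate
Product: 18 3-[(3E)-4-methylhex-3-en-5-yn-1-yl]furan
Conditions: K2CO3, MeOH, 0 °C to rt
Reagents that add atoms: dimethyl (1-diazo-2-oxopropyl)phosphonate 17, COP(=O)(OC)C(=[N+]=[N-])C(C)=O
Why: Seyferth–Gilbert homologation in its Ohira–Bestmann form: methanolysis of 17 gives the diazomethylphosphonate anion, which olefinates the aldehyde, and loss of N2 with 1,2-hydrogen shift of the alkylidene carbene gives the terminal alkyne with the E alkene unchanged.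

Step 11
Reactants: 18 3-[(3E)-4-methylhex-3-en-5-yn-1-yl]furan (1.3 equiv); 14 tert-butyl{[(2S,3E)-5-bromo-1-(furan-3-yl)-4-methylpent-3-en-2-yl]oxy}dimethylsilane
Product: 20 tert-butyl{[(2S,3E,6E,8E)-1,11-di(furan-3-yl)-4,8-dimethylundeca-3,6,8-trien-2-yl]oxy}dimethylsilane, via dienylzirconocene chloride 19 (not isolated)
Conditions: 18, Cp2Zr(H)Cl (1.2 equiv to 18), THF, rt; then 14, Pd(PPh3)4 (5 mol%), THF, rt
Reagents that add atoms: none
Why: Hydrozirconation adds Zr–H syn across the terminal alkyne with zirconium at the terminal carbon (the trisubstituted alkene is inert), and the resulting E,E-dienyl group should transfer to the η3-allyl complex [(allyl)Pd(PPh3)2]Br formed from 14 and couple at its unhindered CH2 end (Negishi-type alkenylzirconium–allyl halide coupling) with retention of all alkene geometries, while the silyloxy-bearing carbon is not involved.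

Step 12
Reactants: 20 tert-butyl{[(2S,3E,6E,8E)-1,11-di(furan-3-yl)-4,8-dimethylundeca-3,6,8-trien-2-yl]oxy}dimethylsilane
Product: 21 (2S,3E,6E,8E)-1,11-di(furan-3-yl)-4,8-dimethylundeca-3,6,8-trien-2-ol
Conditions: TBAF, THF, 0 °C to rt
Reagents that add atoms: none
Why: Fluoride-mediated desilylation, driven by Si–F bond formation, should release the secondary allylic alcohol without affecting the skipped triene or the furans.

Step 13
Reactants: 21 (2S,3E,6E,8E)-1,11-di(furan-3-yl)-4,8-dimethylundeca-3,6,8-trien-2-ol
Product: 22 (2S,3E,6E,8E)-1,11-di(furan-3-yl)-4,8-dimethylundeca-3,6,8-trien-2-yl acetate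
Conditions: Ac2O, pyridine, DMAP (cat.), CH2Cl2, 0 °C to rt
Reagents that add atoms: acetic anhydride, CC(=O)OC(C)=O
Why: DMAP-catalysed O-acylation leaves the C–O bond of the stereocentre intact, so the S configuration is retained in the target.

**Compound list**

1 | furan-3-carbaldehyde | O=Cc1ccoc1 | starting material
2 | trimethyl phosphonoacetate | COC(=O)CP(=O)(OC)OC | starting material
3 | methyl (2E)-3-(furan-3-yl)prop-2-enoate | COC(=O)/C=C/c1ccoc1 | intermediate
4 | methyl 3-(furan-3-yl)propanoate | COC(=O)CCc1ccoc1 | intermediate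
5 | 3-(furan-3-yl)propanal | O=CCCc1ccoc1 | intermediate
6 | nitrosobenzene | O=Nc1ccccc1 | starting material
7 | D-proline, (2R)-pyrrolidine-2-carboxylic acid, catalyst | OC(=O)[C@H]1CCCN1 | starting material
8 | ethyl 2-(triphenylphosphoranylidene)propanoate | CCOC(=O)C(C)=P(c1ccccc1)(c1ccccc1)c1ccccc1 | starting material
9 | (2S)-3-(furan-3-yl)-2-[(phenylamino)oxy]propanal, not isolated | O=C[C@H](Cc1ccoc1)ONc1ccccc1 | intermediate
10 | ethyl (2E,4S)-5-(furan-3-yl)-2-methyl-4-[(phenylamino)oxy]pent-2-enoate | CCOC(=O)/C(C)=C/[C@H](Cc1ccoc1)ONc1ccccc1 | intermediate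
11 | ethyl (2E,4S)-5-(furan-3-yl)-4-hydroxy-2-methylpent-2-enoate | CCOC(=O)/C(C)=C/[C@H](Cc1ccoc1)O | intermediate
12 | ethyl (2E,4S)-4-[(tert-butyldimethylsilyl)oxy]-5-(furan-3-yl)-2-methylpent-2-enoate | CCOC(=O)/C(C)=C/[C@H](Cc1ccoc1)O[Si](C)(C)C(C)(C)C | intermediate
13 | (2E,4S)-4-[(tert-butyldimethylsilyl)oxy]-5-(furan-3-yl)-2-methylpent-2-en-1-ol | OC/C(C)=C/[C@H](Cc1ccoc1)O[Si](C)(C)C(C)(C)C | intermediate
14 | tert-butyl{[(2S,3E)-5-bromo-1-(furan-3-yl)-4-methylpent-3-en-2-yl]oxy}dimethylsilane | BrC/C(C)=C/[C@H](Cc1ccoc1)O[Si](C)(C)C(C)(C)C | intermediate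
15 | 2-(triphenylphosphoranylidene)propanal | CC(C=O)=P(c1ccccc1)(c1ccccc1)c1ccccc1 | starting material
16 | (2E)-5-(furan-3-yl)-2-methylpent-2-enal | O=C/C(C)=C/CCc1ccoc1 | intermediate
17 | dimethyl (1-diazo-2-oxopropyl)phosphonate | COP(=O)(OC)C(=[N+]=[N-])C(C)=O | starting material
18 | 3-[(3E)-4-methylhex-3-en-5-yn-1-yl]furan | C#C/C(C)=C/CCc1ccoc1 | intermediate
19 | chlorobis(cyclopentadienyl)[(1E,3E)-6-(furan-3-yl)-3-methylhexa-1,3-dien-1-yl]zirconium, not isolated | Cl[Zr](/C=C/C(C)=C/CCc1ccoc1)(C1C=CC=C1)C1C=CC=C1 | intermediate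
20 | tert-butyl{[(2S,3E,6E,8E)-1,11-di(furan-3-yl)-4,8-dimethylundeca-3,6,8-trien-2-yl]oxy}dimethylsilane | CC(C)(C)[Si](C)(C)O[C@H](/C=C(\C)C/C=C/C(C)=C/CCc1ccoc1)Cc1ccoc1 | intermediate
21 | (2S,3E,6E,8E)-1,11-di(furan-3-yl)-4,8-dimethylundeca-3,6,8-trien-2-ol | O[C@H](/C=C(\C)C/C=C/C(C)=C/CCc1ccoc1)Cc1ccoc1 | intermediate
22 | (2S,3E,6E,8E)-1,11-di(furan-3-yl)-4,8-dimethylundeca-3,6,8-trien-2-yl acetate | CC(=O)O[C@H](/C=C(\C)C/C=C/C(C)=C/CCc1ccoc1)Cc1ccoc1 | target

**Step count.** Total: 13 steps. Longest linear sequence: 11 steps (steps 1–8 and 11–13); steps 9 and 10 branch from aldehyde 5.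

**Steps most likely to fail**

Step 4. The α-branched ylide may olefinate slowly, so that the α-anilinooxy aldehyde racemises through its enol or enamine, or condenses with itself, before it is trapped. Fallback: set out from 5 and oxygenate with dibenzoyl peroxide under a sterically shielding amine catalyst ((S)-2-(triphenylmethyl)pyrrolidine, 10 mol%, hydroquinone, THF, 0 °C; the S catalyst is expected to give the S aldehyde). This α-benzoyloxylation should give the configurationally more robust (2S)-2-(benzoyloxy)-3-(furan-3-yl)propanal F1, which can be handled and then olefinated with 8 (CH2Cl2, rt) to ethyl (2E,4S)-4-(benzoyloxy)-5-(furan-3-yl)-2-methylpent-2-enoate F2. Ethanolysis of the benzoate (K2CO3, EtOH, 0 °C) comes back to the route at 11.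

Step 11. Transfer of the dienyl group from zirconium to palladium may be slow, leaving time for the allylpalladium intermediate to isomerise (loss of the E geometry, branched coupling) or to eliminate to a diene, and for the zirconium reagent to be protonated. Fallback: set out from 18 and hydroborate with pinacolborane (Cp2Zr(H)Cl 10 mol%, Et3N 10 mol%, neat, 60 °C) to 2-[(1E,3E)-6-(furan-3-yl)-3-methylhexa-1,3-dien-1-yl]-4,4,5,5-tetramethyl-1,3,2-dioxaborolane F3. This isolable boronate is joined to 14 by Suzuki–Miyaura coupling (Pd(PPh3)4, aq. K3PO4, THF, 50 °C), coming back to the route at 20.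

Step 10. Methoxide may add in conjugate fashion to the enal or to the diazoalkene intermediate, diverting material to a homopropargylic methyl ether. Fallback: set out from 16 by Corey–Fuchs homologation in aprotic media: CBr4, PPh3, CH2Cl2, 0 °C should give 3-[(3E)-6,6-dibromo-4-methylhexa-3,5-dien-1-yl]furan F4. Treatment with n-BuLi (2.1 equiv, THF, −78 °C, then aq. NH4Cl) brings about bromine–lithium exchange, rearrangement and protonation, coming back to the route at 18.

**Further compounds**

F1 | step 4 | (2S)-2-(benzoyloxy)-3-(furan-3-yl)propanal | O=C[C@H](Cc1ccoc1)OC(=O)c1ccccc1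
F2 | step 4 | ethyl (2E,4S)-4-(benzoyloxy)-5-(furan-3-yl)-2-methylpent-2-enoate | CCOC(=O)/C(C)=C/[C@H](Cc1ccoc1)OC(=O)c1ccccc1
F3 | step 11 | 2-[(1E,3E)-6-(furan-3-yl)-3-methylhexa-1,3-dien-1-yl]-4,4,5,5-tetramethyl-1,3,2-dioxaborolane | CC1(C)OB(/C=C/C(C)=C/CCc2ccoc2)OC1(C)C
F4 | step 10 | 3-[(3E)-6,6-dibromo-4-methylhexa-3,5-dien-1-yl]furan | BrC(Br)=C/C(C)=C/CCc1ccoc1
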